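## Structural features

The target is a furan-2(5H)-one (ring atoms O1, C2, C3, C4, C5) in which every ring carbon is substituted. C2 is the lactone carbonyl, C3 carries the 1-acetoxybutyl chain, C4 carries bromine, and C5 carries the exocyclic bromomethylene carbon C6. The only stereocentre is C1' of the side chain (R); it is allylic to C3=C4, bears the acetate and has no stereogenic neighbour. The C5=C6 double bond is a second stereochemical element and must be Z, with the C6 bromine on the side of O1. The fragile parts are the acetate, the C4–Br bond (a vinylogous acyl bromide that amines, alkoxides and low-valent metals attack) and the cross-conjugated dienyl lactone, which is a Michael acceptor and can isomerise about C5=C6. In open-chain precursors the C1' hydrogen lies next to a ketone, so its configuration can be lost under basic conditions. The real difficulty is to place two different vinylic bromines, at C4 and at C6, with full regio- and geometric control on a small electrophilic ring without touching C1'. The key step uses the fact that C5 is bonded to C4, O1 and C6 at once: an alkyne supplies C5 and C6, C4 is a dibromomethylene carbon that spends one bromine in the coupling and keeps the other, and the carboxyl oxygen closes the ring onto the same alkyne carbon.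

## Logic of the disconnections

17 to 16. The acetyl–oxygen bond at C1' is cut, so the last step is an exchange of the oxygen substituent (silyl for acetyl). An acetate would not survive the organolithium addition or the saponification, and as an allylic ester it is a liability in the palladium step. A bulky silyl ether survives all of these and enlarges the C1' substituent, which the key step needs. The gain is one protecting group that serves from 4 to 16. The demand is an exchange that never breaks the C1'–O bond and uses no nucleophilic amine; a Lewis-acid-catalysed acetolysis meets both and avoids a separate fluoride deprotection.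

16 to 15. The C6–Br bond is traced back to a C6–Si bond. Silicon can be carried into the ring-forming step by an alkyne, it records the C5=C6 geometry set there, and it leaves by ipso substitution at the carbon where bromine is wanted. The gain is that the exocyclic bromine need not be introduced by addition and elimination on a methylene lactone. The demand is substitution with retention and no attack on C3=C4.

15 to 12 and 13. The C4–C5 and O1–C5 bonds are cut; this is the key disconnection. C5 and C6 become the two carbons of 13, O1 and C2 the carboxyl group of 12, and C4 the dibromomethylene carbon of 12. The ring, the exocyclic alkene and the C4 halogen come from one convergent operation, and C1' is a spectator. The demand is threefold: reaction of only the bromine cis to the carboxyl group, a single coupling, and 5-exo closure with anti addition so that silicon ends cis to O1.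

12 to 11. The acid is traced to its ethyl ester, because a free acid cannot be carried through the olefination. The demand is hydrolysis at the ester carbonyl without attack on the CBr2 carbon or the silyl ether.

11 to 8 and 9. The C3=C4 double bond is cut to a ketone carbonyl at C3 and the CBr2 unit of 9. This brings in C4 and both bromines in one step and leaves an α-keto ester whose ketone is activated by the neighbouring ester. The demand is olefination of a hindered ketone without enolisation towards C1'.

8 to 7, and 7 to 4 and 5. The ester carbon C2 is traced to the oxygen-bearing vinyl carbon of 5: the C=CH2 bond of 7 is a masked C2=O, and the C2–C3 bond is cut to the acyl group of 4 and the α-anion of 5. This adds the missing carbon as an acyl anion equivalent at the correct oxidation level. The demand is a single addition to the amide and a cleavage that touches only the enol ether.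

4 to 3, 3 to 2, 2 to 1. These are functional-group changes at an unchanged carbon chain: the Si–O bond, the amide C–N bond, and the C2–O bond from the C2–N bond of 1. The C1' centre is taken from the chiral pool and no asymmetric step is needed. The demand is diazotisation with retention of configuration.

## Other disconnections considered

Alternative 1: The cut is O1–C5, with C3–C4–C5 treated as a 2-bromoallyl cation stored in a gem-dibromocyclopropane. In the forward sense the Morita–Baylis–Hillman alcohol A1 would be acetylated, cyclopropanated with dibromocarbene and freed from its tert-butyl ester to give acid A2. Silver trifluoroacetate would then ionise one C–Br bond, the three-membered ring would open across C3–C5, and the carboxyl group would trap C5 to give A3.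
- In its favour: the acetate is carried from the start, so no protecting group is needed, which is better than the chosen plan. The ring atoms come from a C4 aldehyde, an acrylate and a haloform, which is cheaper than a D-amino acid. The bromine sits on the central carbon of the allyl cation and can only end at C4. The cyclopropane stereocentre is destroyed, so its configuration is irrelevant. The C4–Br bond is never exposed to a low-valent metal, which is also better than the chosen plan.
- Against it here: A3 has a CH2 group at C5 and lacks C6. The bromomethylene would have to be attached afterwards by enolisation and condensation at C5 of a base-sensitive 4-bromobutenolide that also carries an acetate. Dibromocarbene is electrophilic and the acrylate double bond is electron-poor. The carboxyl group must finish cis to C5, which requires loss of the bromide cis to it and inward rotation at the fully substituted C3. Enantiopure A1 from an aliphatic aldehyde would need a resolution.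
- Comparison: on structure, the chosen key step delivers the ring, C6 and both halogen positions, whereas the alternative delivers only the ring. On mechanism, both hinge on which of two geminal bromines reacts, decided by sterics in the chosen plan and by torquoselectivity in the alternative. On step economy, A3 would be reached in about five steps, but adding C6 would take several more, so the total is unlikely to be shorter.

Alternative 2: The cut is C3–C4. The enol ester A4 would be made by O-acylation of a bromopyruvate ester enolate with a protected β-hydroxy acid chloride. Deprotonation at the acyl α-carbon and attack of the enolate on the methyl ester carbon would close the tetronic acid A5. Vilsmeier-type bromination of the C4 hydroxyl (oxalyl bromide, DMF) would then lead to 16.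
- In its favour: the Z bromomethylene and the C1' centre are in place before the ring closes, so no late halogenation at C6 is needed. The stereocentre would come from catalytic asymmetric hydrogenation of a β-keto ester. The route is convergent and would reach 16 in about six steps against nine, so step economy is better than in the chosen plan.
- Against it here: the enolate is β to a silyloxy group and can eliminate it. Enolates of enol esters can fragment to a ketene and an enolate or shift the acyl group from O to C. The Z geometry of A4 must be set in the O-acylation of a bromopyruvate enolate, which is not reliably controlled. The β-bromoacrylate part of A4 is itself an electrophile towards the base.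
- Comparison: on structure, both plans close the one ring; the alternative forms one C–C bond and the chosen plan one C–C and one C–O bond. On mechanism, the alternative is a strongly basic anionic closure on a substrate with two base-labile sites, whereas the chosen plan runs with a tertiary amine at room temperature. Geometry control is equal in kind: from the precursor alkene in the alternative, from anti addition and retentive substitution in the chosen plan.

Alternative 3: The cuts are C2–C3 and C2–O1, with C2 supplied by carbon monoxide. The dibromoenone A6 would come from a silyl-protected propargylic alcohol by acylation of its acetylide and anti addition of bromine. Zerovalent palladium would insert into the C–Br bond β to the ketone, which is cis to the acetyl group, CO would insert, and the enol oxygen of the methyl ketone would capture the acylpalladium to give A7. Bromine addition and dehydrobromination at the exocyclic methylene would then give 16.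
- In its favour: the two C–Br bonds of A6 are differentiated electronically (β against α to the ketone), a firmer basis for site selectivity than the steric argument of the chosen plan, and so better on that point. The lactone carbonyl comes from CO with full atom economy. 16 would be reached in about five or six steps, shorter than the chosen plan.
- Against it here: carbon monoxide under pressure runs against the aim of a safe route. Bromine addition to an electron-poor ynone need not be cleanly anti, and only the E isomer can cyclise. The acylpalladium may be trapped at carbon instead of oxygen. A7 is a methylene lactone of a type prone to dimerisation and polymerisation. The C6 bromine must then be set by addition and elimination, where the geometry is under thermodynamic control only.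
- Comparison: on structure, the alternative builds the carbonyl end of the ring last and leaves C6 unfunctionalised, whereas the chosen plan builds the C5 end and marks C6 with silicon. On mechanism, both are palladium-catalysed and both leave an activated C4–Br in the product, so the risk of over-reaction is equal. On step economy the alternative is better. The chosen plan is preferred for safety and for the silicon-controlled geometry at C6.

Key step: step 8

Remark on the chemistry: in the uncyclised coupling product 14 the carboxyl and alkynyl groups are cis, but bromine outranks the alkynyl carbon on the same alkene carbon, so the correct descriptor of 14 is E.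

Step 1
Reactants: 1 D-norvaline
Product: 2 (R)-2-hydroxypentanoic acid
Conditions: NaNO2, 1 M H2SO4 (aq), 0 °C → rt
Reagents that add atoms: water, O
Why: Diazotisation of the α-amino acid; neighbouring-group participation by the carboxylate gives a double inversion, so the hydroxyl group replaces the amine with net retention and the 2R centre is kept.

Step 2
Reactants: 2 (R)-2-hydroxypentanoic acid
Product: 3 (R)-2-hydroxy-N-methoxy-N-methylpentanamide
Conditions: MeNHOMe·HCl, EDC·HCl, HOBt, N-methylmorpholine, CH2Cl2, 0 °C → rt
Reagents that add atoms: N,O-dimethylhydroxylamine hydrochloride, CNOC.Cl
Why: Carbodiimide amidation through an active ester; the amine outcompetes the secondary hydroxyl, and an α-hydroxy acid has no oxazolone pathway, so C2 should not epimerise.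

Step 3
Reactants: 3 (R)-2-hydroxy-N-methoxy-N-methylpentanamide
Product: 4 (R)-2-(tert-butyldimethylsilyloxy)-N-methoxy-N-methylpentanamide
Conditions: TBSCl, imidazole, DMF, rt
Reagents that add atoms: tert-butyldimethylsilyl chloride, CC(C)(C)[Si](C)(C)Cl
Why: Standard silylation of a secondary alcohol; the silyl ether withstands the organolithium, ozonolysis and hydrolysis steps and later supplies the steric bulk next to the dibromoalkene.

Step 4
Reactants: 4 (R)-2-(tert-butyldimethylsilyloxy)-N-methoxy-N-methylpentanamide; 5 ethyl vinyl ether
Product: 7 (R)-4-(tert-butyldimethylsilyloxy)-2-ethoxyhept-1-en-3-one, via 1-ethoxyvinyllithium 6 (not isolated)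
Conditions: 5, t-BuLi, THF, −78 → 0 °C; then 4, −78 → −20 °C; aq NH4Cl
Reagents that add atoms: none
Why: α-Lithiation of the vinyl ether gives the acyl anion equivalent 6, which adds only once to the Weinreb amide because the N-methoxy chelate holds the tetrahedral adduct until the quench; α-silyloxy Weinreb amides are configurationally stable to organolithium addition at low temperature.

Step 5
Reactants: 7 (R)-4-(tert-butyldimethylsilyloxy)-2-ethoxyhept-1-en-3-one
Product: 8 ethyl (R)-3-(tert-butyldimethylsilyloxy)-2-oxohexanoate
Conditions: O3, CH2Cl2/MeOH, −78 °C; then Me2S, −78 °C → rt
Reagents that add atoms: ozone, O=[O+][O-]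
Why: Ozonolysis of the electron-rich enol ether double bond turns the ethoxy-bearing carbon into the ester carbonyl and releases the CH2 carbon as formaldehyde; the ketone and silyl ether are inert, and the neutral, cold conditions with reductive quench should leave C3 untouched.

Step 6
Reactants: 8 ethyl (R)-3-(tert-butyldimethylsilyloxy)-2-oxohexanoate; 9 carbon tetrabromide
Product: 11 ethyl (R)-3,3-dibromo-2-[1-(tert-butyldimethylsilyloxy)butyl]prop-2-enoate, via (dibromomethylene)triphenylphosphorane 10 (not isolated)
Conditions: 9, PPh3, Zn dust, CH2Cl2, rt; then 8, 0 °C → rt
Reagents that add atoms: none
Why: Ramirez dibromo-olefination (the first stage of the Corey–Fuchs sequence): ylide 10 undergoes a Wittig reaction at the ketone carbonyl, which the adjacent ester makes strongly electrophilic. Zinc replaces the second phosphine equivalent, so neither a bromophosphonium bromide nor an amine base is present to cleave the silyl ether or enolise C3.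

Step 7
Reactants: 11 ethyl (R)-3,3-dibromo-2-[1-(tert-butyldimethylsilyloxy)butyl]prop-2-enoate
Product: 12 (R)-3,3-dibromo-2-[1-(tert-butyldimethylsilyloxy)butyl]prop-2-enoic acid
Conditions: LiOH·H2O, THF/H2O (3:1), rt; then 1 M HCl to pH 3, 0 °C
Reagents that add atoms: lithium hydroxide, [Li+].[OH-]
Why: Saponification of the ethyl ester by acyl–oxygen cleavage; hydroxide should prefer the ester carbonyl to the hindered, fully substituted CBr2 carbon, and the silyl ether tolerates LiOH and a brief cold acidification.

Step 8
Reactants: 12 (R)-3,3-dibromo-2-[1-(tert-butyldimethylsilyloxy)butyl]prop-2-enoic acid; 13 ethynyltrimethylsilane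
Product: 15 (R,Z)-4-bromo-3-[1-(tert-butyldimethylsilyloxy)butyl]-5-[(trimethylsilyl)methylene]furan-2(5H)-one, via (R,E)-3-bromo-2-[1-(tert-butyldimethylsilyloxy)butyl]-5-(trimethylsilyl)pent-2-en-4-ynoic acid 14 (not isolated)
Conditions: 13 (1.05 equiv, slow addition), PdCl2(PPh3)2 (5 mol %), CuI (10 mol %), Et3N (3 equiv), MeCN, rt, argon
Reagents that add atoms: none
Why: Tandem Sonogashira coupling and lactonisation; the closest known reaction type is the coupling of (Z)-3-halopropenoic acids with terminal alkynes that closes directly to (Z)-5-ylidenefuran-2(5H)-ones, combined with the trans-selective monoalkynylation of 1,1-dibromoalkenes. The divalent palladium precatalyst is reduced to zerovalent palladium, which inserts into the C–Br bond trans to the silyloxybutyl branch and cis to the carboxylate, because that bromine is the less hindered one and the carboxylate can guide the metal to it. Transfer of the copper acetylide of 13 and reductive elimination form C4–C5 and give 14, in which carboxylate and alkyne are cis. The carboxylate oxygen then adds anti across the metal-coordinated triple bond at the near alkyne carbon, a 5-exo-dig closure that forms O1–C5; the 6-endo-dig mode would have to attack the carbon that bears the trimethylsilyl group and is disfavoured. Protodemetalation with retention places hydrogen trans and silicon cis to O1, which is the Z geometry; no stereocentre is formed and C1' takes no part. The step needs coupling at one bromine only: the gem-dibromide should react faster than the monobromide left behind, the alkyne is limited to about one equivalent and added slowly, and the base is a tertiary amine that cannot displace the C4–Br of 15. Acid that has coupled at the other bromine cannot lactonise and is separated from neutral 15 by a bicarbonate wash.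

Step 9
Reactants: 15 (R,Z)-4-bromo-3-[1-(tert-butyldimethylsilyloxy)butyl]-5-[(trimethylsilyl)methylene]furan-2(5H)-one
Product: 16 (R,Z)-4-bromo-5-(bromomethylene)-3-[1-(tert-butyldimethylsilyloxy)butyl]furan-2(5H)-one
Conditions: NBS (1.1 equiv), MeCN, 0 °C → rt, dark
Reagents that add atoms: N-bromosuccinimide, O=C1CCC(=O)N1Br
Why: Electrophilic ipso-bromodesilylation of a vinylsilane: the bromine electrophile attacks C6, which is β to the ring oxygen and ipso to silicon, and the C5 cation is stabilised by O1 and by the C–Si bond. Loss of the silyl group after least-motion rotation gives retention; no free bromide is present to add and invert, and the Z isomer is also the less strained one because an E bromine would clash with the C4 bromine.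

Step 10
Reactants: 16 (R,Z)-4-bromo-5-(bromomethylene)-3-[1-(tert-butyldimethylsilyloxy)butyl]furan-2(5H)-one
Product: 17 (R)-1-[(Z)-4-bromo-5-(bromomethylene)-2-oxo-2,5-dihydrofuran-3-yl]butyl acetate
Conditions: Ac2O, FeCl3 (10 mol %), 0 °C → rt
Reagents that add atoms: acetic anhydride, CC(=O)OC(C)=O
Why: Lewis-acid-catalysed acetolysis of a silyl ether (direct silyl ether to acetate exchange): the ether oxygen is acylated and the silyl group leaves as its acetate, so the C1'–O bond is never broken and the R configuration is retained. The acidic, amine-free medium should spare the C4–Br bond and the dienyl lactone, and the electron-poor ring disfavours ionisation at C1'.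

Compound list

1 | D-norvaline, (R)-2-aminopentanoic acid | CCC[C@@H](N)C(=O)O | starting material
2 | (R)-2-hydroxypentanoic acid | CCC[C@@H](O)C(=O)O | intermediate
3 | (R)-2-hydroxy-N-methoxy-N-methylpentanamide | CCC[C@@H](O)C(=O)N(C)OC | intermediate
4 | (R)-2-(tert-butyldimethylsilyloxy)-N-methoxy-N-methylpentanamide | CCC[C@@H](O[Si](C)(C)C(C)(C)C)C(=O)N(C)OC | intermediate
5 | ethyl vinyl ether | C=COCC | starting material
6 | 1-ethoxyvinyllithium | [Li]C(=C)OCC | intermediate (not isolated)
7 | (R)-4-(tert-butyldimethylsilyloxy)-2-ethoxyhept-1-en-3-one | CCC[C@@H](O[Si](C)(C)C(C)(C)C)C(=O)C(=C)OCC | intermediate
8 | ethyl (R)-3-(tert-butyldimethylsilyloxy)-2-oxohexanoate | CCC[C@@H](O[Si](C)(C)C(C)(C)C)C(=O)C(=O)OCC | intermediate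
9 | carbon tetrabromide | BrC(Br)(Br)Br | starting material
10 | (dibromomethylene)triphenylphosphorane | BrC(Br)=P(c1ccccc1)(c1ccccc1)c1ccccc1 | intermediate (not isolated)
11 | ethyl (R)-3,3-dibromo-2-[1-(tert-butyldimethylsilyloxy)butyl]prop-2-enoate | CCC[C@@H](O[Si](C)(C)C(C)(C)C)C(C(=O)OCC)=C(Br)Br | intermediate
12 | (R)-3,3-dibromo-2-[1-(tert-butyldimethylsilyloxy)butyl]prop-2-enoic acid | CCC[C@@H](O[Si](C)(C)C(C)(C)C)C(C(=O)O)=C(Br)Br | intermediate
13 | ethynyltrimethylsilane | C#C[Si](C)(C)C | starting material
14 | (R,E)-3-bromo-2-[1-(tert-butyldimethylsilyloxy)butyl]-5-(trimethylsilyl)pent-2-en-4-ynoic acid | CCC[C@@H](O[Si](C)(C)C(C)(C)C)/C(C(=O)O)=C(Br)/C#C[Si](C)(C)C | intermediate (not isolated)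
15 | (R,Z)-4-bromo-3-[1-(tert-butyldimethylsilyloxy)butyl]-5-[(trimethylsilyl)methylene]furan-2(5H)-one | CCC[C@@H](O[Si](C)(C)C(C)(C)C)C1=C(Br)/C(=C/[Si](C)(C)C)OC1=O | intermediate
16 | (R,Z)-4-bromo-5-(bromomethylene)-3-[1-(tert-butyldimethylsilyloxy)butyl]furan-2(5H)-one | CCC[C@@H](O[Si](C)(C)C(C)(C)C)C1=C(Br)/C(=C/Br)OC1=O | intermediate
17 | (R)-1-[(Z)-4-bromo-5-(bromomethylene)-2-oxo-2,5-dihydrofuran-3-yl]butyl acetate | CCC[C@@H](OC(C)=O)C1=C(Br)/C(=C/Br)OC1=O | target

Total step count: 10. Longest linear sequence: 10 steps, from 1 to 17; 5, 9 and 13 are commercial and enter in steps 4, 6 and 8.

Least certain steps

Step 8 (key step). The most likely failures are oxidative addition at the bromine cis to the silyloxybutyl group, a second alkynylation at C4 once the lactone has formed (the remaining bromide is then an activated β-bromo enoate), closure in the 6-endo mode, or loss of carbon dioxide and bromide from the carboxylate by anti elimination under the amine and copper conditions. Fallback, setting out from 12 and 13 and returning at 15: 13 is deprotonated with n-BuLi and transmetalated with ZnCl2 to (trimethylsilylethynyl)zinc chloride F1. A Negishi coupling of 12 with F1 (a little over two equivalents, the first forming the zinc carboxylate) under PdCl2(DPEphos) catalysis in THF at 0 °C to rt, free of amine and copper, should give 14, which is now isolated after a mild acidic work-up. A separate 5-exo-dig lactonisation of 14 with catalytic Ag2CO3 in MeCN at rt would then give 15. Both operations are known reaction types, and separating coupling from ring closure lets each selectivity be controlled on its own.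

Step 6. The Wittig addition to a ketone flanked by the silyloxy branch may be slow; enolisation towards C3 would then erode the configuration, and bromophosphonium species could cleave the silyl ether. Fallback, setting out from 8 and returning at 11: dibromomethyllithium F2, preformed from CH2Br2 and lithium diisopropylamide in THF at −90 °C, is added to the ketone of 8 and quenched cold with acetic acid to give ethyl (3R)-2-(dibromomethyl)-2-hydroxy-3-(tert-butyldimethylsilyloxy)hexanoate F3 as a mixture at C2. Dehydration of F3 with SOCl2 and pyridine in CH2Cl2 at 0 °C, in which pyridine removes the acidic CHBr2 proton, should give 11. This replaces the phosphorus ylide by carbenoid addition and elimination.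

Step 9. Ipso attack on the electron-poor dienyl lactone may be sluggish, and the exocyclic geometry may erode through rotation in the β-silyl cation or through bromide addition followed by anti elimination. Fallback, setting out from 15 and returning at 16: protodesilylation with CF3CO2H in CH2Cl2 at 0 °C gives the methylene lactone (R)-4-bromo-3-[1-(tert-butyldimethylsilyloxy)butyl]-5-methylenefuran-2(5H)-one F4, the same structure as A7. Bromine in CH2Cl2 at −78 → 0 °C adds across the exocyclic double bond to give 4,5-dibromo-5-(bromomethyl)-3-[(R)-1-(tert-butyldimethylsilyloxy)butyl]furan-2(5H)-one F5. Et3N at 0 °C then removes HBr to give 16, where the Z isomer is expected to be favoured because it avoids the clash with the C4 bromine. This is one step longer and replaces ipso substitution by addition and elimination.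

Step 10. Exchange at the hindered secondary silyl ether may stall, and prolonged contact with the Lewis acid may isomerise the C5=C6 bond or exchange halide. Fallback, setting out from 16 and returning at 17: catalytic acetyl chloride in dry methanol (HCl formed in the flask) at 0 °C removes the silyl group to give (R,Z)-4-bromo-5-(bromomethylene)-3-(1-hydroxybutyl)furan-2(5H)-one F6. Acetylation of F6 with Ac2O and catalytic Sc(OTf)3 in MeCN at 0 °C, again without an amine, gives 17. This separates deprotection from acylation at the cost of one step.

Further compounds

F1 | step 8 | (trimethylsilylethynyl)zinc chloride | C[Si](C)(C)C#C[Zn]Cl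
F2 | step 6 | dibromomethyllithium | [Li]C(Br)Br
F3 | step 6 | ethyl (3R)-2-(dibromomethyl)-2-hydroxy-3-(tert-butyldimethylsilyloxy)hexanoate (both C2 epimers) | CCC[C@@H](O[Si](C)(C)C(C)(C)C)C(O)(C(Br)Br)C(=O)OCC
F4 | step 9 | (R)-4-bromo-3-[1-(tert-butyldimethylsilyloxy)butyl]-5-methylenefuran-2(5H)-one | CCC[C@@H](O[Si](C)(C)C(C)(C)C)C1=C(Br)C(=C)OC1=O
F5 | step 9 | 4,5-dibromo-5-(bromomethyl)-3-[(R)-1-(tert-butyldimethylsilyloxy)butyl]furan-2(5H)-one (both C5 epimers) | CCC[C@@H](O[Si](C)(C)C(C)(C)C)C1=C(Br)C(Br)(CBr)OC1=O
F6 | step 10 | (R,Z)-4-bromo-5-(bromomethylene)-3-(1-hydroxybutyl)furan-2(5H)-one | CCC[C@@H](O)C1=C(Br)/C(=C/Br)OC1=O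
A1 | alternative 1 | tert-butyl (R)-3-hydroxy-2-methylenehexanoate | CCC[C@@H](O)C(=C)C(=O)OC(C)(C)C
A2 | alternative 1 | 1-[(R)-1-acetoxybutyl]-2,2-dibromocyclopropane-1-carboxylic acid (both ring epimers) | CCC[C@@H](OC(C)=O)C1(CC1(Br)Br)C(=O)O
A3 | alternative 1 | (R)-1-(4-bromo-2-oxo-2,5-dihydrofuran-3-yl)butyl acetate | CCC[C@@H](OC(C)=O)C1=C(Br)COC1=O
A4 | alternative 2 | methyl (Z)-3-bromo-2-{[(R)-3-(tert-butyldimethylsilyloxy)hexanoyl]oxy}prop-2-enoate | CCC[C@@H](O[Si](C)(C)C(C)(C)C)CC(=O)O/C(=C\Br)C(=O)OC
A5 | alternative 2 | (R,Z)-5-(bromomethylene)-3-[1-(tert-butyldimethylsilyloxy)butyl]-4-hydroxyfuran-2(5H)-one | CCC[C@@H](O[Si](C)(C)C(C)(C)C)C1=C(O)/C(=C/Br)OC1=O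
A6 | alternative 3 | (R,E)-3,4-dibromo-5-(tert-butyldimethylsilyloxy)oct-3-en-2-one | CCC[C@@H](O[Si](C)(C)C(C)(C)C)/C(Br)=C(Br)/C(C)=O
A7 | alternative 3 | (R)-4-bromo-3-[1-(tert-butyldimethylsilyloxy)butyl]-5-methylenefuran-2(5H)-one | CCC[C@@H](O[Si](C)(C)C(C)(C)C)C1=C(Br)C(=C)OC1=O
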